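**Plan**
1. Retrosynthesis: the enal goes back to its allylic alcohol. The side chain is cut at the CH2–CH= bond to its first trisubstituted olefin (B-alkyl Suzuki coupling), which leaves a vinyl group on the quaternary ring carbon and an (E)-alkenyl iodide already carrying the epoxy alcohol. The cyclohexane is then cut between the quaternary C(CH3) carbon and the neighbouring CH, while the terminal carbon of the 3-hydroxypropyl arm is re-joined, as a ketal carbon, to the exocyclic olefin carbon.
2. This gives a cyclohexene ketal (a temporary "ring A", from 2-methylcyclohexane-1,3-dione and formaldehyde) tethered through two CH2 groups to a tetrasubstituted vinyl epoxide (from ethyl 2-methylacetoacetate).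
3. Forward order of rings: side-chain oxirane (step 8), tetrasubstituted oxirane (step 19), then the cyclohexane, closed last by an epoxide-initiated cation–olefin cyclisation that runs on into a Grob-type scission of ring A (step 22). The side chain is joined afterwards; desilylation and MnO2 oxidation finish the route.
4. Enabling feature: in the ring the tertiary carbinol C(CH3)(OH) sits beside the quaternary C(CH3) carbon, the imprint of an epoxide opened at its far end by carbon. The next two ring atoms carry the CH–(CH2)3OH arm and the exocyclic C=C(CH3)CHO unit; the arm's terminal carbon and the exocyclic carbon are the two ends of a cleaved six-membered ring, so arm and olefin can arise together by fragmentation of a β-oxygenated cation.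
5. Stereochemistry: ring carbinol and quaternary centre from the Sharpless epoxide (retention and inversion), ring CH from the chair transition state, enal geometry from the quaternary centre of ring A (CBS desymmetrisation), E-olefins from Negishi carboalumination, side-chain carbinol from asymmetric propargylation, oxirane centre from hydroxyl-directed epoxidation.

Key step: step 22

Assumption: in the CBS step hydride is taken to enter anti to the silyloxymethyl group (the sense known for yeast reduction of 2-allyl-2-methyl-1,3-diones); the carbinol centre formed there is erased in step 13.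

**Step 1**
Reactants: 1 3-methylbut-2-enal; 2 allenylboronic acid pinacol ester
Product: 3 (S)-6-methylhept-5-en-1-yn-4-ol
Conditions: (S)-TRIP (5 mol %), 4 Å MS, toluene, −20 °C; aq. NaHCO3
Reagents that add atoms: none
Why: Chiral-phosphoric-acid-catalysed propargylation (allenylboronate addition through a six-membered SE2′ transition state) should give the homopropargylic alcohol, the acid antipode being the one expected to deliver the (S)-carbinol that becomes the side-chain hydroxyl centre.

**Step 2**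
Reactants: 3 (S)-6-methylhept-5-en-1-yn-4-ol
Product: 4 (S)-tert-butyldimethyl[(6-methylhept-5-en-1-yn-4-yl)oxy]silane
Conditions: TBSCl, imidazole, DMF, rt
Reagents that add atoms: tert-butyldimethylsilyl chloride, CC(C)(C)[Si](C)(C)Cl
Why: Standard silylation masks the ionisable allylic alcohol against the Lewis-acidic alane of steps 3 and 6.

**Step 3**
Reactants: 4 (S)-tert-butyldimethyl[(6-methylhept-5-en-1-yn-4-yl)oxy]silane
Product: 6 (S,E)-tert-butyl[(1-iodo-2,6-dimethylhepta-1,5-dien-4-yl)oxy]dimethylsilane, via alkenylalane 5 (not isolated)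
Conditions: Me3Al, Cp2ZrCl2 (20 mol %), H2O (1 equiv), CH2Cl2, −23 °C; then I2, THF, −23 → 0 °C
Reagents that add atoms: trimethylaluminium, C[Al](C)C; iodine, II
Why: Negishi zirconium-catalysed carboalumination adds methyl and aluminium syn across the terminal alkyne with methyl on the inner carbon, and iodinolysis with retention should give the (E)-iodide.

**Step 4**
Reactants: 6 (S,E)-tert-butyl[(1-iodo-2,6-dimethylhepta-1,5-dien-4-yl)oxy]dimethylsilane; 7 (4-bromobut-1-yn-1-yl)trimethylsilane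
Product: 9 (S,E)-tert-butyl{[2,6-dimethyl-11-(trimethylsilyl)undeca-2,6-dien-10-yn-4-yl]oxy}dimethylsilane, via organozinc bromide 8 (not isolated)
Conditions: 7, Zn dust, LiCl, THF, 40 °C; then 6, Pd(PPh3)4 (5 mol %), THF, rt
Reagents that add atoms: none
Why: Negishi coupling of the alkylzinc formed by zinc insertion with the alkenyl iodide should proceed with retention of the E geometry.

**Step 5**
Reactants: 9 (S,E)-tert-butyl{[2,6-dimethyl-11-(trimethylsilyl)undeca-2,6-dien-10-yn-4-yl]oxy}dimethylsilane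
Product: 10 (S,E)-tert-butyl[(2,6-dimethylundeca-2,6-dien-10-yn-4-yl)oxy]dimethylsilane
Conditions: K2CO3 (cat.), MeOH, rt
Reagents that add atoms: none
Why: Methanolysis cleaves only the alkynyl C–Si bond (protodesilylation) and leaves the silyl ether alone.

**Step 6**
Reactants: 10 (S,E)-tert-butyl[(2,6-dimethylundeca-2,6-dien-10-yn-4-yl)oxy]dimethylsilane
Product: 12 tert-butyl{[(4S,6E,10E)-11-iodo-2,6,10-trimethylundeca-2,6,10-trien-4-yl]oxy}dimethylsilane, via alkenylalane 11 (not isolated)
Conditions: Me3Al, Cp2ZrCl2 (20 mol %), H2O (1 equiv), CH2Cl2, −23 °C; then I2, THF, −23 → 0 °C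
Reagents that add atoms: trimethylaluminium, C[Al](C)C; iodine, II
Why: A second Negishi carboalumination–iodination sets the second (E)-trisubstituted olefin as its alkenyl iodide; the trisubstituted olefins already present do not react.

**Step 7**
Reactants: 12 tert-butyl{[(4S,6E,10E)-11-iodo-2,6,10-trimethylundeca-2,6,10-trien-4-yl]oxy}dimethylsilane
Product: 13 (4S,6E,10E)-11-iodo-2,6,10-trimethylundeca-2,6,10-trien-4-ol
Conditions: Bu4NF, THF, 0 °C → rt
Reagents that add atoms: none
Why: Fluoride desilylation frees the hydroxyl that directs the next step.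

**Step 8**
Reactants: 13 (4S,6E,10E)-11-iodo-2,6,10-trimethylundeca-2,6,10-trien-4-ol
Product: 14 (1S,3E,7E)-1-[(2R)-3,3-dimethyloxiran-2-yl]-8-iodo-3,7-dimethylocta-3,7-dien-1-ol
Conditions: VO(acac)2 (5 mol %), t-BuOOH (1.1 equiv), CH2Cl2, 0 °C
Reagents that add atoms: tert-butyl hydroperoxide, CC(C)(C)OO
Why: In this hydroxyl-directed vanadium epoxidation, allylic 1,3-strain with the cis-methyl group puts the carbinol hydrogen in the olefin plane and oxygen is delivered syn to the hydroxyl (threo, oxirane centre R), the allylic olefin reacting much faster than the homoallylic one or the iodoalkene.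

**Step 9**
Reactants: 15 2-methylcyclohexane-1,3-dione; 16 formaldehyde (37 % aqueous)
Product: 17 2-(hydroxymethyl)-2-methylcyclohexane-1,3-dione
Conditions: 37 % aq. HCHO, H2O, rt
Reagents that add atoms: none
Why: Aldol addition of the acidic dione to formaldehyde builds the quaternary carbon that later becomes the enal α-carbon with its CH3 and CHO substituents.

**Step 10**
Reactants: 17 2-(hydroxymethyl)-2-methylcyclohexane-1,3-dione
Product: 18 2-{[(tert-butyldiphenylsilyl)oxy]methyl}-2-methylcyclohexane-1,3-dione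
Conditions: TBDPSCl, imidazole, CH2Cl2, 0 °C → rt
Reagents that add atoms: tert-butyldiphenylsilyl chloride, CC(C)(C)[Si](Cl)(c1ccccc1)c1ccccc1
Why: Silylation under mild base blocks the retro-aldol path and installs an ether robust enough to last until step 26.

**Step 11**
Reactants: 18 2-{[(tert-butyldiphenylsilyl)oxy]methyl}-2-methylcyclohexane-1,3-dione
Product: 19 (2S,3S)-2-{[(tert-butyldiphenylsilyl)oxy]methyl}-3-hydroxy-2-methylcyclohexan-1-one
Conditions: (R)-2-methyl-CBS-oxazaborolidine (20 mol %), catecholborane, toluene, −78 °C; aq. NaHCO3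
Reagents that add atoms: none
Why: The CBS reduction desymmetrises the dione: the catalyst fixes the carbinol as S and hydride enters anti to CH2OTBDPS, so one of the two enantiotopic carbonyls is reduced and the quaternary centre is set.

**Step 12**
Reactants: 19 (2S,3S)-2-{[(tert-butyldiphenylsilyl)oxy]methyl}-3-hydroxy-2-methylcyclohexan-1-one
Product: 20 (6S,7S)-6-{[(tert-butyldiphenylsilyl)oxy]methyl}-6-methyl-1,4-dioxaspiro[4.5]decan-7-ol
Conditions: HOCH2CH2OH, PPTS, benzene, reflux (Dean–Stark)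
Reagents that add atoms: ethylene glycol, OCCO
Why: Acid-catalysed ketalisation of the remaining ketone installs the dioxolane carbon that serves as the leaving carbon in step 22 and ends as the CH2OH carbon of the hydroxypropyl arm.

**Step 13**
Reactants: 20 (6S,7S)-6-{[(tert-butyldiphenylsilyl)oxy]methyl}-6-methyl-1,4-dioxaspiro[4.5]decan-7-ol
Product: 21 (6S)-6-{[(tert-butyldiphenylsilyl)oxy]methyl}-6-methyl-1,4-dioxaspiro[4.5]decan-7-one
Conditions: Dess–Martin periodinane, NaHCO3, CH2Cl2, rt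
Reagents that add atoms: none
Why: Dess–Martin oxidation returns the carbinol to the ketone, so that steps 11–13 amount to an enantioselective mono-ketalisation of the dione.

**Step 14**
Reactants: 21 (6S)-6-{[(tert-butyldiphenylsilyl)oxy]methyl}-6-methyl-1,4-dioxaspiro[4.5]decan-7-one
Product: 22 (6S)-6-{[(tert-butyldiphenylsilyl)oxy]methyl}-6-methyl-1,4-dioxaspiro[4.5]dec-7-en-7-yl trifluoromethanesulfonate
Conditions: KN(SiMe3)2, THF, −78 °C; then PhNTf2
Reagents that add atoms: N-phenylbis(trifluoromethanesulfonimide), O=S(=O)(N(c1ccccc1)S(=O)(=O)C(F)(F)F)C(F)(F)F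
Why: The ketone can enolise only toward its CH2 side, so enolate O-triflation gives a single enol triflate.

**Step 15**
Reactants: 22 (6S)-6-{[(tert-butyldiphenylsilyl)oxy]methyl}-6-methyl-1,4-dioxaspiro[4.5]dec-7-en-7-yl trifluoromethanesulfonate; 23 tributyl(vinyl)stannane
Product: 24 tert-butyl{[(6R)-7-ethenyl-6-methyl-1,4-dioxaspiro[4.5]dec-7-en-6-yl]methoxy}diphenylsilane
Conditions: Pd(PPh3)4 (5 mol %), LiCl, THF, reflux
Reagents that add atoms: none
Why: Stille coupling of the enol triflate with the vinylstannane gives the 1,3-diene whose vinyl group supplies the two tether carbons.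

**Step 16**
Reactants: 25 ethyl 2-methyl-3-oxobutanoate
Product: 26 ethyl (E)-2-methyl-3-{[(trifluoromethyl)sulfonyl]oxy}but-2-enoate
Conditions: Tf2O, aq. Me4NOH, toluene, 5 °C
Reagents that add atoms: trifluoromethanesulfonic anhydride, O=S(=O)(OS(=O)(=O)C(F)(F)F)C(F)(F)F
Why: Enol triflation of the β-keto ester through the non-chelated ammonium enolate should place the triflate trans to the ester (E).

**Step 17**
Reactants: 24 tert-butyl{[(6R)-7-ethenyl-6-methyl-1,4-dioxaspiro[4.5]dec-7-en-6-yl]methoxy}diphenylsilane; 26 ethyl (E)-2-methyl-3-{[(trifluoromethyl)sulfonyl]oxy}but-2-enoate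
Product: 28 ethyl (2E)-5-[(6R)-6-{[(tert-butyldiphenylsilyl)oxy]methyl}-6-methyl-1,4-dioxaspiro[4.5]dec-7-en-7-yl]-2,3-dimethylpent-2-enoate, via alkylborane 27 (not isolated)
Conditions: 9-BBN-H, THF, 0 °C → rt; then 26, Pd(dppf)Cl2 (5 mol %), AsPh3, Cs2CO3, DMF–H2O, rt
Reagents that add atoms: none
Why: 9-BBN adds to the terminal CH2 of the vinyl group only, and the B-alkyl Suzuki–Miyaura coupling replaces the triflate with retention, giving the tetrasubstituted enoate with the two methyl groups trans.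

**Step 18**
Reactants: 28 ethyl (2E)-5-[(6R)-6-{[(tert-butyldiphenylsilyl)oxy]methyl}-6-methyl-1,4-dioxaspiro[4.5]dec-7-en-7-yl]-2,3-dimethylpent-2-enoate
Product: 29 (2E)-5-[(6R)-6-{[(tert-butyldiphenylsilyl)oxy]methyl}-6-methyl-1,4-dioxaspiro[4.5]dec-7-en-7-yl]-2,3-dimethylpent-2-en-1-ol
Conditions: i-Bu2AlH, CH2Cl2, −78 °C; aq. potassium sodium tartrate
Reagents that add atoms: none
Why: 1,2-Reduction of the enoate by the aluminium hydride gives the allylic alcohol needed for the Sharpless step; ketal and silyl ether are inert.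

**Step 19**
Reactants: 29 (2E)-5-[(6R)-6-{[(tert-butyldiphenylsilyl)oxy]methyl}-6-methyl-1,4-dioxaspiro[4.5]dec-7-en-7-yl]-2,3-dimethylpent-2-en-1-ol
Product: 30 [(2S,3S)-3-{2-[(6R)-6-{[(tert-butyldiphenylsilyl)oxy]methyl}-6-methyl-1,4-dioxaspiro[4.5]dec-7-en-7-yl]ethyl}-2,3-dimethyloxiran-2-yl]methanol
Conditions: Ti(OiPr)4 (10 mol %), L-(+)-diethyl tartrate (12 mol %), t-BuOOH, 4 Å MS, CH2Cl2, −20 °C
Reagents that add atoms: tert-butyl hydroperoxide, CC(C)(C)OO
Why: Sharpless asymmetric epoxidation acts only on the allylic-alcohol olefin, and L-(+)-tartrate delivers oxygen to the face that gives the (2S,3S)-oxirane, as with trans-substituted allylic alcohols of the geraniol type.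

**Step 20**
Reactants: 30 [(2S,3S)-3-{2-[(6R)-6-{[(tert-butyldiphenylsilyl)oxy]methyl}-6-methyl-1,4-dioxaspiro[4.5]dec-7-en-7-yl]ethyl}-2,3-dimethyloxiran-2-yl]methanol
Product: 31 (2R,3S)-3-{2-[(6R)-6-{[(tert-butyldiphenylsilyl)oxy]methyl}-6-methyl-1,4-dioxaspiro[4.5]dec-7-en-7-yl]ethyl}-2,3-dimethyloxirane-2-carbaldehyde
Conditions: Dess–Martin periodinane, NaHCO3, CH2Cl2, 0 °C
Reagents that add atoms: none
Why: Buffered Dess–Martin oxidation gives the epoxy aldehyde, which cannot epimerise because its α-carbon is fully substituted (the descriptor changes only through ligand priority).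

**Step 21**
Reactants: 31 (2R,3S)-3-{2-[(6R)-6-{[(tert-butyldiphenylsilyl)oxy]methyl}-6-methyl-1,4-dioxaspiro[4.5]dec-7-en-7-yl]ethyl}-2,3-dimethyloxirane-2-carbaldehyde
Product: 32 tert-butyl{[(6R)-7-{2-[(2S,3S)-3-ethenyl-2,3-dimethyloxiran-2-yl]ethyl}-6-methyl-1,4-dioxaspiro[4.5]dec-7-en-6-yl]methoxy}diphenylsilane
Conditions: Ph3PCH3Br, KN(SiMe3)2, THF, 0 °C; then 31, −78 → 0 °C
Reagents that add atoms: methyltriphenylphosphonium bromide, C[P+](c1ccccc1)(c1ccccc1)c1ccccc1.[Br-]
Why: Wittig methylenation installs the vinyl group that directs the ionisation of the epoxide in step 22 and later carries the side chain.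

**Step 22**
Reactants: 32 tert-butyl{[(6R)-7-{2-[(2S,3S)-3-ethenyl-2,3-dimethyloxiran-2-yl]ethyl}-6-methyl-1,4-dioxaspiro[4.5]dec-7-en-6-yl]methoxy}diphenylsilane
Product: 35 2-hydroxyethyl 3-[(1R,2S,3S,6Z)-6-{1-[(tert-butyldiphenylsilyl)oxy]propan-2-ylidene}-2-ethenyl-3-hydroxy-2,3-dimethylcyclohexyl]propanoate, via tertiary carbocation 33 (not isolated), via dioxolanylium ion 34 (not isolated)
Conditions: MeAlCl2 (1.5 equiv), CH2Cl2, −78 °C; then sat. aq. NaHCO3, −78 °C → rt
Reagents that add atoms: water, O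
Why: Proposed new method: MeAlCl2 opens the epoxide at the tertiary carbon that bears the vinyl group (allyl-stabilised), the CH terminus of the ring-A olefin attacks that carbon with inversion to give the ring-fusion tertiary carbocation 33, and the bond from the adjacent quaternary carbon to the dioxolane carbon then breaks (Grob, retro-Prins type) to leave the exocyclic tetrasubstituted olefin and the dioxolan-2-ylium ion 34, which water turns into the hydroxyethyl ester. The closest known reaction types are the Lewis-acid epoxide-initiated cation–olefin cyclisation and the scission of β-oxygenated tertiary carbocations into olefin and carbonyl (acid cleavage of 1,3-diols, the second stage of Lewis-acid carbonyl–olefin metathesis); running the two as one cascade with a ketal carbon as electrofuge is without precedent. The one ring closed is the cyclohexane, by 6-endo-trig attack of the olefin with endo opening of the epoxide (both oxirane carbons end in the ring) through a chair. The carbinol centre keeps the configuration set by the Sharpless epoxidation, the quaternary centre is formed by inversion at the oxirane carbon, and the CH centre follows from the chair, in which the ring-A CH2 group, held cis to the quaternary ring-A carbon by ring A, lies equatorial. The olefin geometry is passed on from the quaternary ring-A centre: attack occurs anti to its pseudoaxial CH2OTBDPS group, the dioxolane carbon departs on the face of the new bond, and CH2OTBDPS swings to the side of the new CH centre (Z). The step needs C–O cleavage at the right oxirane carbon, secured by the vinyl group, and scission faster than proton loss, 1,2-shift or capture of the cation by the aluminium alkoxide, for which the two oxygen atoms on the departing carbon (a dioxolanylium ion far more stable than the carbocation and unable to add back to the olefin) and the poor migrating ability of the aligned CH2OTBDPS group are relied on.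

**Step 23**
Reactants: 35 2-hydroxyethyl 3-[(1R,2S,3S,6Z)-6-{1-[(tert-butyldiphenylsilyl)oxy]propan-2-ylidene}-2-ethenyl-3-hydroxy-2,3-dimethylcyclohexyl]propanoate
Product: 36 (1S,2S,3R,4Z)-4-{1-[(tert-butyldiphenylsilyl)oxy]propan-2-ylidene}-2-ethenyl-3-(3-hydroxypropyl)-1,2-dimethylcyclohexan-1-ol
Conditions: LiAlH4, THF, 0 °C
Reagents that add atoms: none
Why: Hydride reduction of the ester gives the 3-hydroxypropyl arm and releases ethylene glycol; olefins and the silyl ether are not touched.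

**Step 24**
Reactants: 36 (1S,2S,3R,4Z)-4-{1-[(tert-butyldiphenylsilyl)oxy]propan-2-ylidene}-2-ethenyl-3-(3-hydroxypropyl)-1,2-dimethylcyclohexan-1-ol
Product: 37 (1S,2S,3R,4Z)-3-{3-[(tert-butyldimethylsilyl)oxy]propyl}-4-{1-[(tert-butyldiphenylsilyl)oxy]propan-2-ylidene}-2-ethenyl-1,2-dimethylcyclohexan-1-ol
Conditions: TBSCl, imidazole, DMF, 0 °C
Reagents that add atoms: tert-butyldimethylsilyl chloride, CC(C)(C)[Si](C)(C)Cl
Why: Silylation takes the primary hydroxyl only (the tertiary carbinol is too hindered), which keeps the hydroboration clean.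

**Step 25**
Reactants: 37 (1S,2S,3R,4Z)-3-{3-[(tert-butyldimethylsilyl)oxy]propyl}-4-{1-[(tert-butyldiphenylsilyl)oxy]propan-2-ylidene}-2-ethenyl-1,2-dimethylcyclohexan-1-ol; 14 (1S,3E,7E)-1-[(2R)-3,3-dimethyloxiran-2-yl]-8-iodo-3,7-dimethylocta-3,7-dien-1-ol
Product: 39 (1S,2S,3R,4Z)-3-{3-[(tert-butyldimethylsilyl)oxy]propyl}-4-{1-[(tert-butyldiphenylsilyl)oxy]propan-2-ylidene}-2-{(3E,7E,10S)-10-[(2R)-3,3-dimethyloxiran-2-yl]-10-hydroxy-4,8-dimethyldeca-3,7-dien-1-yl}-1,2-dimethylcyclohexan-1-ol, via alkylborane 38 (not isolated)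
Conditions: 9-BBN-H (3 equiv), THF, rt; then 14, Pd(dppf)Cl2 (10 mol %), AsPh3, Cs2CO3, DMF–H2O, rt
Reagents that add atoms: none
Why: 9-BBN hydroborates only the monosubstituted vinyl group (the tetrasubstituted olefin is inert), and the B-alkyl Suzuki–Miyaura coupling joins the side chain with retention of the iodide geometry under conditions the epoxy alcohol should tolerate.

**Step 26**
Reactants: 39 (1S,2S,3R,4Z)-3-{3-[(tert-butyldimethylsilyl)oxy]propyl}-4-{1-[(tert-butyldiphenylsilyl)oxy]propan-2-ylidene}-2-{(3E,7E,10S)-10-[(2R)-3,3-dimethyloxiran-2-yl]-10-hydroxy-4,8-dimethyldeca-3,7-dien-1-yl}-1,2-dimethylcyclohexan-1-ol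
Product: 40 (1S,2S,3R,4Z)-2-{(3E,7E,10S)-10-[(2R)-3,3-dimethyloxiran-2-yl]-10-hydroxy-4,8-dimethyldeca-3,7-dien-1-yl}-4-(1-hydroxypropan-2-ylidene)-3-(3-hydroxypropyl)-1,2-dimethylcyclohexan-1-ol
Conditions: Bu4NF, THF, rt
Reagents that add atoms: none
Why: Fluoride desilylation removes both silyl ethers; the trisubstituted epoxy alcohol is stable to these mildly basic conditions.

**Step 27**
Reactants: 40 (1S,2S,3R,4Z)-2-{(3E,7E,10S)-10-[(2R)-3,3-dimethyloxiran-2-yl]-10-hydroxy-4,8-dimethyldeca-3,7-dien-1-yl}-4-(1-hydroxypropan-2-ylidene)-3-(3-hydroxypropyl)-1,2-dimethylcyclohexan-1-ol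
Product: 41 (2Z)-2-[(2R,3S,4S)-4-hydroxy-3-{(3E,7E,10S)-10-[(2R)-3,3-dimethyloxiran-2-yl]-10-hydroxy-4,8-dimethyldeca-3,7-dien-1-yl}-2-(3-hydroxypropyl)-3,4-dimethylcyclohexylidene]propanal (CNP0161066.1)
Conditions: MnO2, CH2Cl2, rt
Reagents that add atoms: none
Why: MnO2 allylic oxidation takes only the primary allylic alcohol (the saturated primary, tertiary and epoxy-carbinol hydroxyls are inert) and should leave the olefin geometry alone, giving the target.

**Compound list**
1 | 3-methylbut-2-enal | CC(C)=CC=O | starting material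
2 | allenylboronic acid pinacol ester | C=C=CB1OC(C)(C)C(C)(C)O1 | starting material
3 | (S)-6-methylhept-5-en-1-yn-4-ol | C#CC[C@H](O)C=C(C)C | intermediate
4 | (S)-tert-butyldimethyl[(6-methylhept-5-en-1-yn-4-yl)oxy]silane | C#CC[C@H](O[Si](C)(C)C(C)(C)C)C=C(C)C | intermediate
5 | (E)-alkenyl(dimethyl)alane from 4 (not isolated) | C[Al](C)/C=C(\C)C[C@H](O[Si](C)(C)C(C)(C)C)C=C(C)C | intermediate
6 | (S,E)-tert-butyl[(1-iodo-2,6-dimethylhepta-1,5-dien-4-yl)oxy]dimethylsilane | I/C=C(\C)C[C@H](O[Si](C)(C)C(C)(C)C)C=C(C)C | intermediate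
7 | (4-bromobut-1-yn-1-yl)trimethylsilane | C[Si](C)(C)C#CCCBr | starting material
8 | [4-(trimethylsilyl)but-3-yn-1-yl]zinc bromide (not isolated) | C[Si](C)(C)C#CCC[Zn]Br | intermediate
9 | (S,E)-tert-butyl{[2,6-dimethyl-11-(trimethylsilyl)undeca-2,6-dien-10-yn-4-yl]oxy}dimethylsilane | C[Si](C)(C)C#CCC/C=C(\C)C[C@H](O[Si](C)(C)C(C)(C)C)C=C(C)C | intermediate
10 | (S,E)-tert-butyl[(2,6-dimethylundeca-2,6-dien-10-yn-4-yl)oxy]dimethylsilane | C#CCC/C=C(\C)C[C@H](O[Si](C)(C)C(C)(C)C)C=C(C)C | intermediate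
11 | (E,E)-dienyl(dimethyl)alane from 10 (not isolated) | C[Al](C)/C=C(\C)CC/C=C(\C)C[C@H](O[Si](C)(C)C(C)(C)C)C=C(C)C | intermediate
12 | tert-butyl{[(4S,6E,10E)-11-iodo-2,6,10-trimethylundeca-2,6,10-trien-4-yl]oxy}dimethylsilane | I/C=C(\C)CC/C=C(\C)C[C@H](O[Si](C)(C)C(C)(C)C)C=C(C)C | intermediate
13 | (4S,6E,10E)-11-iodo-2,6,10-trimethylundeca-2,6,10-trien-4-ol | I/C=C(\C)CC/C=C(\C)C[C@H](O)C=C(C)C | intermediate
14 | (1S,3E,7E)-1-[(2R)-3,3-dimethyloxiran-2-yl]-8-iodo-3,7-dimethylocta-3,7-dien-1-ol | I/C=C(\C)CC/C=C(\C)C[C@H](O)[C@H]1OC1(C)C | intermediate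
15 | 2-methylcyclohexane-1,3-dione | CC1C(=O)CCCC1=O | starting material
16 | formaldehyde (37 % aqueous) | C=O | starting material
17 | 2-(hydroxymethyl)-2-methylcyclohexane-1,3-dione | CC1(CO)C(=O)CCCC1=O | intermediate
18 | 2-{[(tert-butyldiphenylsilyl)oxy]methyl}-2-methylcyclohexane-1,3-dione | CC1(CO[Si](c2ccccc2)(c2ccccc2)C(C)(C)C)C(=O)CCCC1=O | intermediate
19 | (2S,3S)-2-{[(tert-butyldiphenylsilyl)oxy]methyl}-3-hydroxy-2-methylcyclohexan-1-one | C[C@]1(CO[Si](c2ccccc2)(c2ccccc2)C(C)(C)C)[C@@H](O)CCCC1=O | intermediate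
20 | (6S,7S)-6-{[(tert-butyldiphenylsilyl)oxy]methyl}-6-methyl-1,4-dioxaspiro[4.5]decan-7-ol | C[C@]1(CO[Si](c2ccccc2)(c2ccccc2)C(C)(C)C)[C@@H](O)CCCC13OCCO3 | intermediate
21 | (6S)-6-{[(tert-butyldiphenylsilyl)oxy]methyl}-6-methyl-1,4-dioxaspiro[4.5]decan-7-one | C[C@]1(CO[Si](c2ccccc2)(c2ccccc2)C(C)(C)C)C(=O)CCCC13OCCO3 | intermediate
22 | (6S)-6-{[(tert-butyldiphenylsilyl)oxy]methyl}-6-methyl-1,4-dioxaspiro[4.5]dec-7-en-7-yl trifluoromethanesulfonate | C[C@]1(CO[Si](c2ccccc2)(c2ccccc2)C(C)(C)C)C(OS(=O)(=O)C(F)(F)F)=CCCC13OCCO3 | intermediate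
23 | tributyl(vinyl)stannane | C=C[Sn](CCCC)(CCCC)CCCC | starting material
24 | tert-butyl{[(6R)-7-ethenyl-6-methyl-1,4-dioxaspiro[4.5]dec-7-en-6-yl]methoxy}diphenylsilane | C[C@]1(CO[Si](c2ccccc2)(c2ccccc2)C(C)(C)C)C(C=C)=CCCC13OCCO3 | intermediate
25 | ethyl 2-methyl-3-oxobutanoate | CCOC(=O)C(C)C(C)=O | starting material
26 | ethyl (E)-2-methyl-3-{[(trifluoromethyl)sulfonyl]oxy}but-2-enoate | CCOC(=O)/C(C)=C(\C)OS(=O)(=O)C(F)(F)F | intermediate
27 | 9-{2-[(6R)-6-{[(tert-butyldiphenylsilyl)oxy]methyl}-6-methyl-1,4-dioxaspiro[4.5]dec-7-en-7-yl]ethyl}-9-borabicyclo[3.3.1]nonane (not isolated) | C[C@]1(CO[Si](c2ccccc2)(c2ccccc2)C(C)(C)C)C(CCB4C5CCCC4CCC5)=CCCC13OCCO3 | intermediate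
28 | ethyl (2E)-5-[(6R)-6-{[(tert-butyldiphenylsilyl)oxy]methyl}-6-methyl-1,4-dioxaspiro[4.5]dec-7-en-7-yl]-2,3-dimethylpent-2-enoate | C[C@]1(CO[Si](c2ccccc2)(c2ccccc2)C(C)(C)C)C(CC/C(C)=C(\C)C(=O)OCC)=CCCC13OCCO3 | intermediate
29 | (2E)-5-[(6R)-6-{[(tert-butyldiphenylsilyl)oxy]methyl}-6-methyl-1,4-dioxaspiro[4.5]dec-7-en-7-yl]-2,3-dimethylpent-2-en-1-ol | C[C@]1(CO[Si](c2ccccc2)(c2ccccc2)C(C)(C)C)C(CC/C(C)=C(\C)CO)=CCCC13OCCO3 | intermediate
30 | [(2S,3S)-3-{2-[(6R)-6-{[(tert-butyldiphenylsilyl)oxy]methyl}-6-methyl-1,4-dioxaspiro[4.5]dec-7-en-7-yl]ethyl}-2,3-dimethyloxiran-2-yl]methanol | C[C@]1(CO[Si](c2ccccc2)(c2ccccc2)C(C)(C)C)C(CC[C@]4(C)O[C@@]4(C)CO)=CCCC13OCCO3 | intermediate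
31 | (2R,3S)-3-{2-[(6R)-6-{[(tert-butyldiphenylsilyl)oxy]methyl}-6-methyl-1,4-dioxaspiro[4.5]dec-7-en-7-yl]ethyl}-2,3-dimethyloxirane-2-carbaldehyde | C[C@]1(CO[Si](c2ccccc2)(c2ccccc2)C(C)(C)C)C(CC[C@]4(C)O[C@@]4(C)C=O)=CCCC13OCCO3 | intermediate
32 | tert-butyl{[(6R)-7-{2-[(2S,3S)-3-ethenyl-2,3-dimethyloxiran-2-yl]ethyl}-6-methyl-1,4-dioxaspiro[4.5]dec-7-en-6-yl]methoxy}diphenylsilane | C[C@]1(CO[Si](c2ccccc2)(c2ccccc2)C(C)(C)C)C(CC[C@]4(C)O[C@@]4(C)C=C)=CCCC13OCCO3 | intermediate
33 | ring-fusion tertiary carbocation of the bicyclic ketal, as its aluminium alkoxide zwitterion (not isolated) | C[C@]1(CO[Si](c2ccccc2)(c2ccccc2)C(C)(C)C)[C+]2CC[C@](C)(O[Al-](C)(Cl)Cl)[C@@](C)(C=C)[C@@H]2CCC13OCCO3 | intermediate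
34 | 2-alkyl-1,3-dioxolan-2-ylium ion of the ring-opened product, as its aluminium alkoxide zwitterion (not isolated) | C/C(CO[Si](c2ccccc2)(c2ccccc2)C(C)(C)C)=C1\CC[C@](C)(O[Al-](C)(Cl)Cl)[C@@](C)(C=C)[C@@H]1CCC3=[O+]CCO3 | intermediate
35 | 2-hydroxyethyl 3-[(1R,2S,3S,6Z)-6-{1-[(tert-butyldiphenylsilyl)oxy]propan-2-ylidene}-2-ethenyl-3-hydroxy-2,3-dimethylcyclohexyl]propanoate | C/C(CO[Si](c2ccccc2)(c2ccccc2)C(C)(C)C)=C1\CC[C@](C)(O)[C@@](C)(C=C)[C@@H]1CCC(=O)OCCO | intermediate
36 | (1S,2S,3R,4Z)-4-{1-[(tert-butyldiphenylsilyl)oxy]propan-2-ylidene}-2-ethenyl-3-(3-hydroxypropyl)-1,2-dimethylcyclohexan-1-ol | C/C(CO[Si](c2ccccc2)(c2ccccc2)C(C)(C)C)=C1\CC[C@](C)(O)[C@@](C)(C=C)[C@@H]1CCCO | intermediate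
37 | (1S,2S,3R,4Z)-3-{3-[(tert-butyldimethylsilyl)oxy]propyl}-4-{1-[(tert-butyldiphenylsilyl)oxy]propan-2-ylidene}-2-ethenyl-1,2-dimethylcyclohexan-1-ol | C/C(CO[Si](c2ccccc2)(c2ccccc2)C(C)(C)C)=C1\CC[C@](C)(O)[C@@](C)(C=C)[C@@H]1CCCO[Si](C)(C)C(C)(C)C | intermediate
38 | B-alkyl-9-borabicyclo[3.3.1]nonane from 37 (boron on the terminal carbon of the former vinyl group; not isolated) | C/C(CO[Si](c2ccccc2)(c2ccccc2)C(C)(C)C)=C1\CC[C@](C)(O)[C@@](C)(CCB4C5CCCC4CCC5)[C@@H]1CCCO[Si](C)(C)C(C)(C)C | intermediate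
39 | (1S,2S,3R,4Z)-3-{3-[(tert-butyldimethylsilyl)oxy]propyl}-4-{1-[(tert-butyldiphenylsilyl)oxy]propan-2-ylidene}-2-{(3E,7E,10S)-10-[(2R)-3,3-dimethyloxiran-2-yl]-10-hydroxy-4,8-dimethyldeca-3,7-dien-1-yl}-1,2-dimethylcyclohexan-1-ol | C/C(CO[Si](c2ccccc2)(c2ccccc2)C(C)(C)C)=C1\CC[C@](C)(O)[C@@](C)(CC/C=C(\C)CC/C=C(\C)C[C@H](O)[C@H]2OC2(C)C)[C@@H]1CCCO[Si](C)(C)C(C)(C)C | intermediate
40 | (1S,2S,3R,4Z)-2-{(3E,7E,10S)-10-[(2R)-3,3-dimethyloxiran-2-yl]-10-hydroxy-4,8-dimethyldeca-3,7-dien-1-yl}-4-(1-hydroxypropan-2-ylidene)-3-(3-hydroxypropyl)-1,2-dimethylcyclohexan-1-ol | C/C(CO)=C1\CC[C@](C)(O)[C@@](C)(CC/C=C(\C)CC/C=C(\C)C[C@H](O)[C@H]2OC2(C)C)[C@@H]1CCCO | intermediate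
41 | (2Z)-2-[(2R,3S,4S)-4-hydroxy-3-{(3E,7E,10S)-10-[(2R)-3,3-dimethyloxiran-2-yl]-10-hydroxy-4,8-dimethyldeca-3,7-dien-1-yl}-2-(3-hydroxypropyl)-3,4-dimethylcyclohexylidene]propanal | C/C(C=O)=C1\CC[C@](C)(O)[C@@](C)(CC/C=C(\C)CC/C=C(\C)C[C@H](O)[C@H]2OC2(C)C)[C@@H]1CCCO | target

**Step count and risks**
Total: 27 steps. Longest linear sequence: 18 steps (15 → 41 through steps 9–15 and 17–27).

Step 22 (proposed new method). What may go wrong: proton loss from the tertiary carbocation, or its capture across the ring by the aluminium alkoxide, before the ketal carbon–carbon bond has turned into alignment with the empty orbital; scission from the other ring-A conformer would also erode the olefin geometry. The fallback uses known chemistry, sets out from 32 and returns at 36; it separates ring closure from scission and makes the scission anionic. SnCl4 in CH2Cl2 at −78 °C closes the same ring by a halide-terminated epoxide–olefin cyclisation to the tertiary chloride F1; chloride is expected to enter anti to the axial methyl of the new quaternary centre, so that the C–Cl bond is equatorial on ring A. PPTS in wet acetone removes the dioxolane to give the β-chloro ketone F2. NaOMe in MeOH adds to the ketone, and the alkoxide expels chloride across the anti-periplanar ring bond in a classical Grob fragmentation to give the methyl ester F3 with the same Z olefin. LiAlH4, as in step 23, then gives 36.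

Step 25. What may go wrong: slow transmetallation and protodeboronation of the hindered alkylborane next to the quaternary centre, together with base-induced opening or migration of the epoxy alcohol during a long coupling. The fallback sets out from 37 and returns at 39; it changes the nucleophile from boron to zinc. Hydroboration–oxidation (9-BBN-H; NaBO3) gives the primary alcohol F4, I2/PPh3/imidazole gives the primary iodide F5, and zinc insertion (Zn dust, LiCl, THF) gives the alkylzinc iodide F6. This is joined to 14 by a Negishi coupling (Pd(OAc)2, SPhos, THF, rt), a coupling known to tolerate free hydroxyl groups and to need no aqueous base.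

Step 11. What may go wrong: poor discrimination between the methyl and silyloxymethyl faces of the dione, so that the quaternary centre (and with it the later enal geometry) is set with low fidelity. The fallback sets out from 15 and returns at 20; it moves the desymmetrisation to the 2-allyl series, where the yeast reduction is well established, and builds the CH2O group afterwards. C-Allylation of 15 (allyl bromide, aq. NaOH) gives the allyl dione F7, and baker's yeast reduction gives the (2S,3S)-hydroxy ketone F8. Ketalisation (ethylene glycol, TsOH) gives the hydroxy ketal F9, and olefin isomerisation ([Ir(cod)(PMePh2)2]PF6 activated with H2, THF) gives the (E)-propenyl compound F10. Ozonolysis with NaBH4 work-up gives the diol F11, and selective silylation of its primary hydroxyl (TBDPSCl, imidazole) gives 20.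

**Further compounds**
F1 | step 22 | cis-fused tertiary chloride: the bicyclic dioxolane ketal of 33 with chlorine on the ring-fusion carbon and free tertiary hydroxyl | C[C@]1(CO[Si](c2ccccc2)(c2ccccc2)C(C)(C)C)[C@]2(Cl)CC[C@](C)(O)[C@@](C)(C=C)[C@@H]2CCC13OCCO3
F2 | step 22 | β-chloro ketone obtained from F1 by removal of the dioxolane | C[C@]1(CO[Si](c2ccccc2)(c2ccccc2)C(C)(C)C)[C@]2(Cl)CC[C@](C)(O)[C@@](C)(C=C)[C@@H]2CCC1=O
F3 | step 22 | methyl 3-[(1R,2S,3S,6Z)-6-{1-[(tert-butyldiphenylsilyl)oxy]propan-2-ylidene}-2-ethenyl-3-hydroxy-2,3-dimethylcyclohexyl]propanoate | C/C(CO[Si](c2ccccc2)(c2ccccc2)C(C)(C)C)=C1\CC[C@](C)(O)[C@@](C)(C=C)[C@@H]1CCC(=O)OC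
F4 | step 25 | primary alcohol from hydroboration–oxidation of the vinyl group of 37 (2-hydroxyethyl on the quaternary ring carbon) | C/C(CO[Si](c2ccccc2)(c2ccccc2)C(C)(C)C)=C1\CC[C@](C)(O)[C@@](C)(CCO)[C@@H]1CCCO[Si](C)(C)C(C)(C)C
F5 | step 25 | primary iodide from F4 (2-iodoethyl on the quaternary ring carbon) | C/C(CO[Si](c2ccccc2)(c2ccccc2)C(C)(C)C)=C1\CC[C@](C)(O)[C@@](C)(CCI)[C@@H]1CCCO[Si](C)(C)C(C)(C)C
F6 | step 25 | alkylzinc iodide from F5 | C/C(CO[Si](c2ccccc2)(c2ccccc2)C(C)(C)C)=C1\CC[C@](C)(O)[C@@](C)(CC[Zn]I)[C@@H]1CCCO[Si](C)(C)C(C)(C)C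
F7 | step 11 | 2-methyl-2-(prop-2-en-1-yl)cyclohexane-1,3-dione | C=CCC1(C)C(=O)CCCC1=O
F8 | step 11 | (2S,3S)-3-hydroxy-2-methyl-2-(prop-2-en-1-yl)cyclohexan-1-one | C[C@]1(CC=C)[C@@H](O)CCCC1=O
F9 | step 11 | (6S,7S)-6-methyl-6-(prop-2-en-1-yl)-1,4-dioxaspiro[4.5]decan-7-ol | C[C@]1(CC=C)[C@@H](O)CCCC13OCCO3
F10 | step 11 | (6S,7S)-6-methyl-6-[(E)-prop-1-en-1-yl]-1,4-dioxaspiro[4.5]decan-7-ol | C[C@]1(/C=C/C)[C@@H](O)CCCC13OCCO3
F11 | step 11 | (6S,7S)-6-(hydroxymethyl)-6-methyl-1,4-dioxaspiro[4.5]decan-7-ol | C[C@]1(CO)[C@@H](O)CCCC13OCCO3
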